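The oxolane ring (O1, C2–C5) holds the aryl group on C2 and the oxymethyl arm on C3 on the same face, while C5 is an unsubstituted carbon next to C4. Read backwards, O1–C2–C3–C4–C5 is a cis γ-butyrolactone with its carbonyl at C5. One carbene-catalysed annulation joins 3,4,5-trimethoxybenzaldehyde to the β-carbon of a four-carbon enal (C2–C3) and closes O1–C5, creating the ring and both cis stereocentres at once. The enal is (E)-4-silyloxybut-2-enal, carried as the bulky tert-butyldiphenylsilyl ether to block silyl transfer to the new C2 alkoxide. The lactone carbonyl then directs a trans aldol at C4 before C5 is taken down to the ring CH2.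

Key step: step 3

Numbering used throughout: oxolane O1, C2 (aryl), C3 (bearing C9H2–O), C4 (bearing the C7 carbonyl), C5 (ring CH2).

Assumption 1: the sense of induction of the aminoindanol-derived triazolium on this aldehyde pair is not known in advance. The two antipodes of the salt are equally available, and the first run shows which is to be used.

Assumption 2: catalyst-bound species of the carbene cycle are described in the Why line of step 3 and carry no number, since none is a free compound.

Assumption 3: the C7 carbinol centre made in step 4 is carried as an epimer mixture and is drawn without configuration until step 7 removes it.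

Step 1
Reactants: 1 cis-but-2-ene-1,4-diol
Product: 2 (Z)-4-(tert-butyldiphenylsilyloxy)but-2-en-1-ol
Conditions: NaH (1.0 equiv), THF, 0 °C to rt; then tBuPh2SiCl (1.0 equiv)
Reagents that add atoms: tert-butyl(chloro)diphenylsilane, CC(C)(C)[Si](Cl)(c1ccccc1)c1ccccc1
Why: O-silylation of the sparingly soluble monosodium alkoxide of the symmetric diol, which reacts faster than the remaining neutral hydroxyl, so the mono-ether should dominate; no stereocentre is formed.

Step 2
Reactants: 2 (Z)-4-(tert-butyldiphenylsilyloxy)but-2-en-1-ol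
Product: 4 (E)-4-(tert-butyldiphenylsilyloxy)but-2-enal, via (Z)-4-(tert-butyldiphenylsilyloxy)but-2-enal 3 (not isolated)
Conditions: [C5H5NH][CrO3Cl] (pyridinium chlorochromate, 1.5 equiv), Celite, CH2Cl2, rt
Reagents that add atoms: none
Why: Chlorochromate oxidation of the primary allylic alcohol gives the Z-enal, which the mildly acidic pyridinium medium should equilibrate to the conjugated, more stable E-enal, while the hindered silyl ether tolerates the acidity.

Step 3
Reactants: 4 (E)-4-(tert-butyldiphenylsilyloxy)but-2-enal; 5 3,4,5-trimethoxybenzaldehyde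
Product: 6 (4S,5S)-4-[(tert-butyldiphenylsilyloxy)methyl]-5-(3,4,5-trimethoxyphenyl)oxolan-2-one (cis lactone)
Conditions: cis-2-mesityl-5a,10b-dihydro-4H,6H-indeno[2,1-b][1,2,4]triazolo[4,3-d][1,4]oxazin-2-ium chloride (10 mol%, using the enantiomer that gives the (4S,5S) lactone), DBU (10 mol%), 5 (2 equiv), slow addition of 4, THF, rt; silica chromatography, then preparative chiral SFC
Reagents that add atoms: none
Why: The free carbene adds to the formyl carbon of 4 and proton transfer gives the extended Breslow intermediate (homoenolate), whose β-carbon C3 attacks the carbonyl of 5 to form C2–C3; tautomerisation to the acyl azolium and attack of the C2 alkoxide on it forms O1–C5 and releases the carbene. This is the known carbene-catalysed homoenolate annulation of enals with aromatic aldehydes to cis-4,5-disubstituted γ-butyrolactones. The lactone ring closes by a 5-exo-trig acyl substitution of the C2 oxygen at the acyl azolium carbon C5. C2 and C3 are both set in the C–C bond-forming event: their cis relationship should follow from the compact, hydrogen-bond-organised transition state of the E-homoenolate and the aldehyde, and their absolute sense from the indane wall of the chiral triazolylidene, which leaves one face of the homoenolate open. The step needs cross-annulation over enal self-annulation and benzoin pathways, and acylation of O2 instead of O9: the N-mesityl triazolylidene favours homoenolate over acyl-anion reactivity, the non-enolisable aldehyde 5 is kept in excess while 4 is added slowly, and the bulky silyl group resists the 1,5 shift from O9 to the C2 alkoxide that would let O9 close the isomeric lactone. Residual trans isomer should be removed on silica and the enantiomeric purity brought to a single enantiomer by the chiral separation before step 4.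

Step 4
Reactants: 6 (4S,5S)-4-[(tert-butyldiphenylsilyloxy)methyl]-5-(3,4,5-trimethoxyphenyl)oxolan-2-one; 5 3,4,5-trimethoxybenzaldehyde
Product: 7 (3S,4S,5S)-4-[(tert-butyldiphenylsilyloxy)methyl]-3-[hydroxy(3,4,5-trimethoxyphenyl)methyl]-5-(3,4,5-trimethoxyphenyl)oxolan-2-one (C7 epimers)
Conditions: LiN(iPr)2 (1.1 equiv), THF, −78 °C; then 5, −78 °C; AcOH quench at −78 °C
Reagents that add atoms: none
Why: Lithium enolate aldol addition in which 5 approaches the planar lactone enolate on the face opposite the adjacent C3 silyloxymethyl arm and the C2 aryl group, which should set C4 trans to C3, while the C7 carbinol forms as an epimer mixture that step 7 erases.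

Step 5
Reactants: 7 (3S,4S,5S)-4-[(tert-butyldiphenylsilyloxy)methyl]-3-[hydroxy(3,4,5-trimethoxyphenyl)methyl]-5-(3,4,5-trimethoxyphenyl)oxolan-2-one
Product: 8 (1S,2S,3R)-2-[(tert-butyldiphenylsilyloxy)methyl]-3-(hydroxymethyl)-1,4-bis(3,4,5-trimethoxyphenyl)butane-1,4-diol (C7 epimers)
Conditions: LiBH4 (3 equiv), THF, 0 °C to rt; then H2O
Reagents that add atoms: none
Why: Borohydride reduction of the lactone to the diol should free the primary C5 hydroxyl and the C2 benzylic hydroxyl without touching the silyl ether or any stereocentre.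

Step 6
Reactants: 8 (1S,2S,3R)-2-[(tert-butyldiphenylsilyloxy)methyl]-3-(hydroxymethyl)-1,4-bis(3,4,5-trimethoxyphenyl)butane-1,4-diol
Product: 10 {(3R,4S,5S)-4-[(tert-butyldiphenylsilyloxy)methyl]-5-(3,4,5-trimethoxyphenyl)oxolan-3-yl}(3,4,5-trimethoxyphenyl)methanol (C7 epimers), via primary tosylate 9 (not isolated)
Conditions: TsCl (1.1 equiv), Et3N, DMAP (cat.), THF, 0 °C; then KOtBu, 0 °C to rt
Reagents that add atoms: none
Why: Selective sulfonylation of the only primary hydroxyl followed by intramolecular Williamson etherification (5-exo-tet SN2 at C5 by the C2 alkoxide) should re-form O1–C5 without any bond to C2 being broken, so the cis C2/C3 and trans C3/C4 relationships are kept, and the four-membered closure through O7 cannot compete.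

Step 7
Reactants: 10 {(3R,4S,5S)-4-[(tert-butyldiphenylsilyloxy)methyl]-5-(3,4,5-trimethoxyphenyl)oxolan-3-yl}(3,4,5-trimethoxyphenyl)methanol
Product: 11 {(3R,4S,5S)-4-[(tert-butyldiphenylsilyloxy)methyl]-5-(3,4,5-trimethoxyphenyl)oxolan-3-yl}(3,4,5-trimethoxyphenyl)methanone
Conditions: Dess–Martin periodinane, NaHCO3, CH2Cl2, 0 °C to rt
Reagents that add atoms: none
Why: Dess–Martin oxidation of the only free alcohol, a secondary benzylic carbinol, should give the aryl ketone from both C7 epimers under buffered conditions that leave C4 in its more stable trans arrangement.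

Step 8
Reactants: 11 {(3R,4S,5S)-4-[(tert-butyldiphenylsilyloxy)methyl]-5-(3,4,5-trimethoxyphenyl)oxolan-3-yl}(3,4,5-trimethoxyphenyl)methanone
Product: 12 [(3R,4S,5S)-4-(hydroxymethyl)-5-(3,4,5-trimethoxyphenyl)oxolan-3-yl](3,4,5-trimethoxyphenyl)methanone (target)
Conditions: HF·pyridine, pyridine, THF, 0 °C to rt
Reagents that add atoms: none
Why: Fluoride cleavage of the primary silyl ether under acidic rather than basic conditions, so that the β-alkoxy ketone should neither open by E1cB loss of O1 nor epimerise at C4.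

Compound list
1 | cis-but-2-ene-1,4-diol | OC/C=C\CO | starting material
2 | (Z)-4-(tert-butyldiphenylsilyloxy)but-2-en-1-ol | OC/C=C\CO[Si](c1ccccc1)(c1ccccc1)C(C)(C)C | intermediate
3 | (Z)-4-(tert-butyldiphenylsilyloxy)but-2-enal | O=C/C=C\CO[Si](c1ccccc1)(c1ccccc1)C(C)(C)C | intermediate (not isolated)
4 | (E)-4-(tert-butyldiphenylsilyloxy)but-2-enal | O=C/C=C/CO[Si](c1ccccc1)(c1ccccc1)C(C)(C)C | intermediate
5 | 3,4,5-trimethoxybenzaldehyde | COc1cc(C=O)cc(OC)c1OC | starting material
6 | (4S,5S)-4-[(tert-butyldiphenylsilyloxy)methyl]-5-(3,4,5-trimethoxyphenyl)oxolan-2-one | O=C1C[C@@H](CO[Si](c2ccccc2)(c2ccccc2)C(C)(C)C)[C@@H](c2cc(OC)c(OC)c(OC)c2)O1 | intermediate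
7 | (3S,4S,5S)-4-[(tert-butyldiphenylsilyloxy)methyl]-3-[hydroxy(3,4,5-trimethoxyphenyl)methyl]-5-(3,4,5-trimethoxyphenyl)oxolan-2-one, C7 epimers | O=C1[C@H](C(O)c2cc(OC)c(OC)c(OC)c2)[C@@H](CO[Si](c2ccccc2)(c2ccccc2)C(C)(C)C)[C@@H](c2cc(OC)c(OC)c(OC)c2)O1 | intermediate
8 | (1S,2S,3R)-2-[(tert-butyldiphenylsilyloxy)methyl]-3-(hydroxymethyl)-1,4-bis(3,4,5-trimethoxyphenyl)butane-1,4-diol, C7 epimers | OC[C@H](C(O)c1cc(OC)c(OC)c(OC)c1)[C@@H](CO[Si](c1ccccc1)(c1ccccc1)C(C)(C)C)[C@@H](c1cc(OC)c(OC)c(OC)c1)O | intermediate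
9 | C5 mono-p-toluenesulfonate of triol 8 | Cc1ccc(cc1)S(=O)(=O)OC[C@H](C(O)c1cc(OC)c(OC)c(OC)c1)[C@@H](CO[Si](c1ccccc1)(c1ccccc1)C(C)(C)C)[C@@H](c1cc(OC)c(OC)c(OC)c1)O | intermediate (not isolated)
10 | {(3R,4S,5S)-4-[(tert-butyldiphenylsilyloxy)methyl]-5-(3,4,5-trimethoxyphenyl)oxolan-3-yl}(3,4,5-trimethoxyphenyl)methanol, C7 epimers | COc1cc(C(O)[C@H]2CO[C@H](c3cc(OC)c(OC)c(OC)c3)[C@@H]2CO[Si](c3ccccc3)(c3ccccc3)C(C)(C)C)cc(OC)c1OC | intermediate
11 | {(3R,4S,5S)-4-[(tert-butyldiphenylsilyloxy)methyl]-5-(3,4,5-trimethoxyphenyl)oxolan-3-yl}(3,4,5-trimethoxyphenyl)methanone | COc1cc(C(=O)[C@H]2CO[C@H](c3cc(OC)c(OC)c(OC)c3)[C@@H]2CO[Si](c3ccccc3)(c3ccccc3)C(C)(C)C)cc(OC)c1OC | intermediate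
12 | [(3R,4S,5S)-4-(hydroxymethyl)-5-(3,4,5-trimethoxyphenyl)oxolan-3-yl](3,4,5-trimethoxyphenyl)methanone | COc1cc(C(=O)[C@H]2CO[C@H](c3cc(OC)c(OC)c(OC)c3)[C@@H]2CO)cc(OC)c1OC | target

Total step count: 8. Longest linear sequence: 8 steps (1 to 12); aldehyde 5 enters in steps 3 and 4.

Steps most likely to fail

First, step 3. The process at risk is weak enantiofacial control by the carbene, together with enal self-annulation or loss of silyloxide from the homoenolate competing with addition to 5. The fallback replaces catalyst control by an auxiliary-controlled anti-aldol; it sets out from aldehyde 5 and returns at lactone 6.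
- Commercial (S)-4-benzyl-2-oxazolidinone is N-acylated (nBuLi, pent-4-enoyl chloride, THF, −78 °C) to (S)-4-benzyl-3-(pent-4-enoyl)oxazolidin-2-one F1.
- The MgCl2-catalysed anti-aldol addition of F1 to 5 (MgCl2 10 mol%, Et3N, Me3SiCl, EtOAc, rt) runs through the chelated Z-enolate and should give the anti adduct as its trimethylsilyl ether F2.
- Mild acid (1 M HCl, THF) should release the (2R,3S) anti-aldol imide F3.
- LiBH4 (THF, H2O 1 equiv, 0 °C) cleaves the auxiliary reductively to (1S,2S)-2-allyl-1-(3,4,5-trimethoxyphenyl)propane-1,3-diol F4.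
- tBuPh2SiCl and imidazole (CH2Cl2, 0 °C) silylate the primary hydroxyl only, giving the primary silyl ether F5.
- Lemieux–Johnson cleavage of the vinyl group (OsO4 cat., NaIO4, 2,6-lutidine, dioxane–H2O) gives the aldehyde, which closes onto the benzylic hydroxyl as the lactol F6.
- TEMPO (cat.) and PhI(OAc)2 in CH2Cl2 oxidise the lactol to 6.

Second, step 6. The process at risk is sulfonylation spreading from the primary to a benzylic hydroxyl, whose sulfonate would ionise and scramble C2, or base-induced silyl migration from O9 to O2 followed by closure through O9. The fallback differentiates the hydroxyls before the lactone is opened and closes the ring by a neutral Mitsunobu cyclodehydration; it sets out from aldol adduct 7 and returns at target 12.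
- The C7 hydroxyl of 7 is silylated (tBuMe2SiOTf, 2,6-lutidine, CH2Cl2, −78 °C) to the C7 tert-butyldimethylsilyl ether F7.
- LiBH4 (THF, 0 °C to rt) gives the 1,4-diol F8, in which only the C5 and C2 hydroxyls are free.
- PPh3 and diisopropyl azodicarboxylate (THF, 0 °C) activate the primary C5 oxygen, which the C2 hydroxyl displaces with retention at C2, to give the bis-silylated oxolane F9.
- Bu4NF buffered with AcOH (THF, rt) removes both silyl groups to give the oxolane diol F10.
- MnO2 (CH2Cl2, rt) oxidises only the benzylic C7 carbinol, giving 12.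

Third, step 4. The process at risk is reversal of the aldol addition before or during the quench and incomplete addition to the electron-rich aldehyde. The fallback is an irreversible Claisen-type C-acylation followed by ketone reduction; it sets out from lactone 6 and returns at 7.
- The enolate of 6 (LiN(iPr)2, 2.2 equiv, THF, −78 °C) is acylated with 1-(3,4,5-trimethoxybenzoyl)imidazole to the trans β-keto lactone F11, in which C4 is under thermodynamic control.
- NaBH4 (MeOH, −20 °C) reduces the ketone and should leave the lactone, giving 7 as its C7 epimers.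

Further compounds
F1 | step 3 | (S)-4-benzyl-3-(pent-4-enoyl)oxazolidin-2-one | C=CCCC(=O)N1[C@@H](Cc2ccccc2)COC1=O
F2 | step 3 | (S)-4-benzyl-3-[(2R,3S)-2-allyl-3-(trimethylsilyloxy)-3-(3,4,5-trimethoxyphenyl)propanoyl]oxazolidin-2-one | C=CC[C@@H](C(=O)N1[C@@H](Cc2ccccc2)COC1=O)[C@@H](c1cc(OC)c(OC)c(OC)c1)O[Si](C)(C)C
F3 | step 3 | (S)-4-benzyl-3-[(2R,3S)-2-allyl-3-hydroxy-3-(3,4,5-trimethoxyphenyl)propanoyl]oxazolidin-2-one | C=CC[C@@H](C(=O)N1[C@@H](Cc2ccccc2)COC1=O)[C@@H](c1cc(OC)c(OC)c(OC)c1)O
F4 | step 3 | (1S,2S)-2-allyl-1-(3,4,5-trimethoxyphenyl)propane-1,3-diol | C=CC[C@@H](CO)[C@@H](c1cc(OC)c(OC)c(OC)c1)O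
F5 | step 3 | (1S,2S)-2-[(tert-butyldiphenylsilyloxy)methyl]-1-(3,4,5-trimethoxyphenyl)pent-4-en-1-ol | C=CC[C@@H](CO[Si](c1ccccc1)(c1ccccc1)C(C)(C)C)[C@@H](c1cc(OC)c(OC)c(OC)c1)O
F6 | step 3 | (4S,5S)-4-[(tert-butyldiphenylsilyloxy)methyl]-5-(3,4,5-trimethoxyphenyl)oxolan-2-ol, anomer mixture | OC1C[C@@H](CO[Si](c2ccccc2)(c2ccccc2)C(C)(C)C)[C@@H](c2cc(OC)c(OC)c(OC)c2)O1
F7 | step 6 | (3S,4S,5S)-3-[(tert-butyldimethylsilyloxy)(3,4,5-trimethoxyphenyl)methyl]-4-[(tert-butyldiphenylsilyloxy)methyl]-5-(3,4,5-trimethoxyphenyl)oxolan-2-one, C7 epimers | O=C1[C@H](C(O[Si](C)(C)C(C)(C)C)c2cc(OC)c(OC)c(OC)c2)[C@@H](CO[Si](c2ccccc2)(c2ccccc2)C(C)(C)C)[C@@H](c2cc(OC)c(OC)c(OC)c2)O1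
F8 | step 6 | (1S,2S,3R)-4-(tert-butyldimethylsilyloxy)-2-[(tert-butyldiphenylsilyloxy)methyl]-3-(hydroxymethyl)-1,4-bis(3,4,5-trimethoxyphenyl)butan-1-ol, C7 epimers | OC[C@H](C(O[Si](C)(C)C(C)(C)C)c1cc(OC)c(OC)c(OC)c1)[C@@H](CO[Si](c1ccccc1)(c1ccccc1)C(C)(C)C)[C@@H](c1cc(OC)c(OC)c(OC)c1)O
F9 | step 6 | (2S,3S,4R)-4-[(tert-butyldimethylsilyloxy)(3,4,5-trimethoxyphenyl)methyl]-3-[(tert-butyldiphenylsilyloxy)methyl]-2-(3,4,5-trimethoxyphenyl)oxolane, C7 epimers | COc1cc(C(O[Si](C)(C)C(C)(C)C)[C@H]2CO[C@H](c3cc(OC)c(OC)c(OC)c3)[C@@H]2CO[Si](c3ccccc3)(c3ccccc3)C(C)(C)C)cc(OC)c1OC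
F10 | step 6 | [(3R,4S,5S)-4-(hydroxymethyl)-5-(3,4,5-trimethoxyphenyl)oxolan-3-yl](3,4,5-trimethoxyphenyl)methanol, C7 epimers | COc1cc(C(O)[C@H]2CO[C@H](c3cc(OC)c(OC)c(OC)c3)[C@@H]2CO)cc(OC)c1OC
F11 | step 4 | (3S,4S,5S)-4-[(tert-butyldiphenylsilyloxy)methyl]-3-(3,4,5-trimethoxybenzoyl)-5-(3,4,5-trimethoxyphenyl)oxolan-2-one | O=C1[C@H](C(=O)c2cc(OC)c(OC)c(OC)c2)[C@@H](CO[Si](c2ccccc2)(c2ccccc2)C(C)(C)C)[C@@H](c2cc(OC)c(OC)c(OC)c2)O1
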